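**Retrosynthetic overview**

1. Target numbering: C1 and C3 carry the carboxamides, C2 the (E)-heptenyl group, C4=C5 is the ring alkene, C6 carries the pentyl group. The C4=C5/C6–H array is traced back by reductive 1,3-transposition to enone 12 (C4 ketone, C5=C6 alkene).
2. Enone 12 comes from 1,5-diketone 10 by aldol condensation that forms the C5–C6 bond. 10 comes from catalytic asymmetric Michael addition (C2–C3 bond) of acetoacetamide 9 to dienamide 7, and 7 from Knoevenagel condensation of (E)-oct-2-enal 6 with β-keto amide 5.
3. Enabling feature: C2 is an aldehyde carbon flanked by the α-carbons (C1, C3) of two β-keto amides, C6 and C4 are their ketone carbons in a 1,5-relationship, and C5 is the acetyl methyl group. One enal and two β-keto amides therefore hold every carbon and both amide groups.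
4. Stereochemistry: C2 is set by the Michael catalyst. C1 and C3 stay epimerisable (γ of the enone, α to the ketone) and settle trans to C2. C6 is set last by suprafacial hydrogen delivery from an allylic diazene.
5. Ring formation: the single carbocycle is closed once, in step 5.

Key step: step 5

Remark: the sense of induction of the squaramide in step 5 cannot be predicted with certainty; the route is written for the catalyst pseudoenantiomer (quinine- or quinidine-derived) that gives the (3R)-configured adduct 10.

**Route**

Step 1
Reactants: 1 Meldrum's acid (2,2-dimethyl-1,3-dioxane-4,6-dione); 2 hexanoyl chloride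
Product: 3 5-(1-hydroxyhexylidene)-2,2-dimethyl-1,3-dioxane-4,6-dione
Conditions: pyridine (2 equiv), CH2Cl2, 0 °C to rt
Reagents that add atoms: hexanoyl chloride (2), CCCCCC(Cl)=O
Why: C-acylation of the strongly acidic cyclic malonate should give the enolised acyl Meldrum's acid; no stereocentre is formed.

Step 2
Reactants: 3 acyl Meldrum's acid; 4 isobutylamine (2-methylpropan-1-amine)
Product: 5 N-(2-methylpropyl)-3-oxooctanamide
Conditions: toluene, 110 °C, 2 h
Reagents that add atoms: isobutylamine (4), CC(C)CN
Why: thermal loss of acetone and CO2 should release hexanoylketene, which the amine traps as the β-keto amide (acylketene aminolysis).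

Step 3
Reactants: 5 N-(2-methylpropyl)-3-oxooctanamide; 6 (E)-oct-2-enal
Product: 7 (4E)-2-hexanoyl-N-(2-methylpropyl)deca-2,4-dienamide (2E/2Z mixture)
Conditions: piperidine (10 mol %), AcOH (10 mol %), 4 Å MS, CH2Cl2, 0 °C to rt
Reagents that add atoms: (E)-oct-2-enal (6), CCCCC/C=C/C=O
Why: Knoevenagel condensation at the aldehyde carbon should give the doubly activated diene with the 4E alkene of the enal intact; the geometry of the new alkene is irrelevant because that carbon becomes sp3 in step 5.

Step 4
Reactants: 8 2,2,6-trimethyl-4H-1,3-dioxin-4-one; 4 isobutylamine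
Product: 9 N-(2-methylpropyl)-3-oxobutanamide
Conditions: xylene, 140 °C, 1 h, acetone distilled off
Reagents that add atoms: isobutylamine (4), CC(C)CN
Why: cycloreversion of the dioxinone should give acetylketene, which the amine traps as the acetoacetamide.

Step 5
Reactants: 7 (4E)-2-hexanoyl-N-(2-methylpropyl)deca-2,4-dienamide; 9 N-(2-methylpropyl)-3-oxobutanamide
Product: 12 (1R,2S,3S)-2-[(1E)-hept-1-en-1-yl]-N1,N3-bis(2-methylpropyl)-6-oxo-4-pentylcyclohex-4-ene-1,3-dicarboxamide, via Michael adduct 10 (not isolated), via aldol ketol 11 (not isolated)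
Conditions: quinine-derived 3,5-bis(trifluoromethyl)phenyl squaramide (5 mol %), CH2Cl2, −20 °C; then pyrrolidine (20 mol %), AcOH (20 mol %), 4 Å MS, 40 °C
Reagents that add atoms: N-(2-methylpropyl)-3-oxobutanamide (9), CC(=O)CC(=O)NCC(C)C
Why: The squaramide should hold the two carbonyl groups of 7 by hydrogen bonding while its quinuclidine nitrogen delivers the enol of 9 to one face of the doubly activated β-carbon (1,4-addition), and pyrrolidinium acetate should then turn the acetyl group of 10 into its less substituted enamine, which adds to the hexanoyl carbonyl before ketol 11 loses water to the conjugated enone. The closest known reaction types are the catalytic asymmetric Michael addition of 1,3-dicarbonyl compounds to alkylidene 1,3-dicarbonyl compounds and the amine-mediated aldol condensation of the resulting 1,5-diketones to Hagemann-type cyclohexenones. The only ring closes in a 6-(enolexo)-exo-trig aldol addition that joins the acetyl methyl carbon to the hexanoyl carbonyl carbon (C5–C6 in target numbering). The heptenyl-bearing centre (C2) is set by the catalyst in the Michael step and cannot epimerise afterwards, whereas the two carboxamide-bearing centres (C3, α to the ketone, and C1, γ of the enone) should equilibrate through enol, enamine and dienamine forms to the all-equatorial arrangement trans to C2. The step needs 1,4- and not 1,6-addition (a 1,6-adduct of a 1,3-dicarbonyl nucleophile can revert while the 1,4-adduct is drained by cyclisation) and attack by the methyl and not the methylene enamine (the methyl ketone gives the less hindered enamine and an unsubstituted nucleophilic carbon). The 2E and 2Z isomers and the 2H-pyran valence isomer of 7, together with all diastereomers of 10 and 11, should converge on the single diastereomer 12.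

Step 6
Reactants: 12 enone; 13 p-toluenesulfonyl hydrazide
Product: 14 (1R,2S,3S)-2-[(1E)-hept-1-en-1-yl]-N1,N3-bis(2-methylpropyl)-6-[2-(4-methylbenzenesulfonyl)hydrazinylidene]-4-pentylcyclohex-4-ene-1,3-dicarboxamide
Conditions: TsNHNH2 (1.2 equiv), AcOH (cat.), EtOH, rt to 40 °C
Reagents that add atoms: p-toluenesulfonyl hydrazide (13), Cc1ccc(cc1)S(=O)(=O)NN
Why: hydrazone formation should occur at the only ketone while the secondary amides stay inert, and the adjacent carboxamide centre can still equilibrate through the ene-hydrazine, so the trans,trans arrangement is kept.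

Step 7
Reactants: 14 tosylhydrazone
Product: 17 (1R,2R,3S,6R)-2-[(1E)-hept-1-en-1-yl]-N1,N3-bis(2-methylpropyl)-6-pentylcyclohex-4-ene-1,3-dicarboxamide, via boryl hydrazine 15 (not isolated), via allylic diazene 16 (not isolated)
Conditions: catecholborane (3 equiv), CHCl3, 0 °C; then NaOAc·3H2O (3 equiv), 60 °C
Reagents that add atoms: none
Why: catecholborane should add hydride to the C=N carbon along the axial trajectory on the face opposite the heptenyl group (anti to the pseudo-axial hydrogen of the adjacent carboxamide carbon), acetate then releases p-toluenesulfinate, and allylic diazene 16 loses N2 in a suprafacial retro-ene reaction that moves the alkene to C4=C5 and places hydrogen on C6 on the diazene face, which leaves the pentyl group cis to both carboxamides (reductive 1,3-transposition of an enone tosylhydrazone).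

**Compound list**

1 | Meldrum's acid (2,2-dimethyl-1,3-dioxane-4,6-dione) | CC1(C)OC(=O)CC(=O)O1 | starting material
2 | hexanoyl chloride | CCCCCC(Cl)=O | starting material
3 | 5-(1-hydroxyhexylidene)-2,2-dimethyl-1,3-dioxane-4,6-dione | CCCCCC(O)=C1C(=O)OC(C)(C)OC1=O | intermediate
4 | isobutylamine (2-methylpropan-1-amine) | CC(C)CN | starting material
5 | N-(2-methylpropyl)-3-oxooctanamide | CCCCCC(=O)CC(=O)NCC(C)C | intermediate
6 | (E)-oct-2-enal | CCCCC/C=C/C=O | starting material
7 | (4E)-2-hexanoyl-N-(2-methylpropyl)deca-2,4-dienamide (2E/2Z mixture) | CCCCC/C=C/C=C(C(=O)CCCCC)C(=O)NCC(C)C | intermediate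
8 | 2,2,6-trimethyl-4H-1,3-dioxin-4-one | CC1=CC(=O)OC(C)(C)O1 | starting material
9 | N-(2-methylpropyl)-3-oxobutanamide | CC(=O)CC(=O)NCC(C)C | intermediate
10 | (3R)-2-acetyl-3-[(1E)-hept-1-en-1-yl]-4-hexanoyl-N1,N5-bis(2-methylpropyl)pentanediamide (epimer mixture at C2 and C4) | CCCCC/C=C/[C@H](C(C(C)=O)C(=O)NCC(C)C)C(C(=O)CCCCC)C(=O)NCC(C)C | intermediate (not isolated)
11 | (2S)-2-[(1E)-hept-1-en-1-yl]-4-hydroxy-N1,N3-bis(2-methylpropyl)-6-oxo-4-pentylcyclohexane-1,3-dicarboxamide (mixture at the other centres) | CCCCC/C=C/[C@H]1C(C(=O)NCC(C)C)C(O)(CCCCC)CC(=O)C1C(=O)NCC(C)C | intermediate (not isolated)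
12 | (1R,2S,3S)-2-[(1E)-hept-1-en-1-yl]-N1,N3-bis(2-methylpropyl)-6-oxo-4-pentylcyclohex-4-ene-1,3-dicarboxamide (heptenyl trans to both carboxamides) | CCCCC/C=C/[C@H]1[C@H](C(=O)NCC(C)C)C(CCCCC)=CC(=O)[C@@H]1C(=O)NCC(C)C | intermediate
13 | p-toluenesulfonyl hydrazide | Cc1ccc(cc1)S(=O)(=O)NN | starting material
14 | tosylhydrazone of 12, (1R,2S,3S) | CCCCC/C=C/[C@H]1[C@H](C(=O)NCC(C)C)C(CCCCC)=CC(=NNS(=O)(=O)c2ccc(C)cc2)[C@@H]1C(=O)NCC(C)C | intermediate
15 | N-(1,3,2-benzodioxaborol-2-yl) allylic tosylhydrazine from 14 (hydrazine nitrogen on the ring face of the heptenyl group, trans to the adjacent carboxamide) | CCCCC/C=C/[C@H]1[C@H](C(=O)NCC(C)C)C(CCCCC)=C[C@@H](N(B2Oc3ccccc3O2)NS(=O)(=O)c2ccc(C)cc2)[C@@H]1C(=O)NCC(C)C | intermediate (not isolated)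
16 | allylic monoalkyl diazene (N=NH on the ring face of the heptenyl group, trans to the adjacent carboxamide) | CCCCC/C=C/[C@H]1[C@H](C(=O)NCC(C)C)C(CCCCC)=C[C@@H](N=N)[C@@H]1C(=O)NCC(C)C | intermediate (not isolated)
17 | (1R,2R,3S,6R)-2-[(1E)-hept-1-en-1-yl]-N1,N3-bis(2-methylpropyl)-6-pentylcyclohex-4-ene-1,3-dicarboxamide | CCCCC/C=C/[C@H]1[C@H](C(=O)NCC(C)C)[C@H](CCCCC)C=C[C@@H]1C(=O)NCC(C)C | target

**Step count and risks**

Total steps: 7. Longest linear sequence: 6 steps (steps 1, 2, 3, 5, 6, 7); step 4 is a one-step branch.

Steps most likely to fail: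

1. Step 5. Process: after the Michael addition the ring may close through another nucleophile of 10 (the α-methylene of the hexanoyl group onto the acetyl carbonyl, an enol oxygen or an amide nitrogen). Reversible Michael addition may also erode the enantiomeric purity or exchange the two keto amide units. Fallback, setting out from 7 and returning at 12: commercial 4-chloroacetoacetyl chloride is treated with 4 (Et3N, CH2Cl2, −20 °C) to give 4-chloro-N-(2-methylpropyl)-3-oxobutanamide F1. PPh3 in toluene converts it into [4-(2-methylpropylamino)-2,4-dioxobutyl]triphenylphosphonium chloride F2, and aqueous Na2CO3 gives the stabilised ylide N-(2-methylpropyl)-3-oxo-4-(triphenylphosphoranylidene)butanamide F3. With NaH in THF the active methylene of F3 adds to 7 to give the ylide-bearing Michael adduct F4. On heating, F4 closes the same ring bond by intramolecular Wittig olefination, in which only the ylide carbon can reach the hexanoyl carbonyl. This gives racemic 12, which is resolved by preparative chromatography on a chiral stationary phase; the unwanted enantiomer (1S,2R,3R)-enone F5 is discarded.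

2. Step 7. Process: poor or reversed facial selectivity in the hydride addition to the hydrazone, which would place hydrogen on the wrong face of C6 and give the pentyl epimer. Fallback, setting out from 12 and returning at 16: Luche reduction (NaBH4, CeCl3·7H2O, MeOH, −78 °C) should show the same facial bias as the hydrazone and, in this scenario, give the allylic alcohol with hydroxyl cis to the adjacent carboxamide F6. Mitsunobu displacement with 2-nitrobenzenesulfonylhydrazide (PPh3, DEAD, THF, −30 °C) inverts that centre and gives the N-allyl-N-(2-nitrobenzenesulfonyl)hydrazine F7. On warming, F7 loses the sulfinic acid to give diazene 16 with nitrogen on the required face, and 16 goes on to 17 as in the route. If the ketone shows the opposite bias, a bulky hydride such as L-Selectride is used to obtain F6.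

3. Step 3. Process: conjugate addition of 5 to the enal instead of condensation, a second addition of 5 to 7, and drift of 7 into its 2H-pyran valence isomer. Fallback, setting out from 5 and returning at 7: triethyl orthoformate and Ac2O (120 °C) give 2-(ethoxymethylidene)-N-(2-methylpropyl)-3-oxooctanamide F8. After N-deprotonation with NaH, F8 is treated at −78 °C in THF with lithium bis[(E)-hept-1-enyl]cuprate F9 (from (E)-1-iodohept-1-ene, t-BuLi and CuI). Conjugate addition followed by loss of ethoxide gives 7 without any free enal in the flask.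

**Further compounds**

F1 | step 5 | 4-chloro-N-(2-methylpropyl)-3-oxobutanamide | ClCC(=O)CC(=O)NCC(C)C
F2 | step 5 | [4-(2-methylpropylamino)-2,4-dioxobutyl]triphenylphosphonium chloride | [Cl-].O=C(C[P+](c1ccccc1)(c1ccccc1)c1ccccc1)CC(=O)NCC(C)C
F3 | step 5 | N-(2-methylpropyl)-3-oxo-4-(triphenylphosphoranylidene)butanamide | O=C(C=P(c1ccccc1)(c1ccccc1)c1ccccc1)CC(=O)NCC(C)C
F4 | step 5 | racemic 3-[(1E)-hept-1-en-1-yl]-4-hexanoyl-N1,N5-bis(2-methylpropyl)-2-[2-(triphenylphosphoranylidene)acetyl]pentanediamide | CCCCC/C=C/C(C(C(=O)C=P(c1ccccc1)(c1ccccc1)c1ccccc1)C(=O)NCC(C)C)C(C(=O)CCCCC)C(=O)NCC(C)C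
F5 | step 5 | (1S,2R,3R)-2-[(1E)-hept-1-en-1-yl]-N1,N3-bis(2-methylpropyl)-6-oxo-4-pentylcyclohex-4-ene-1,3-dicarboxamide (enantiomer of 12) | CCCCC/C=C/[C@@H]1[C@@H](C(=O)NCC(C)C)C(CCCCC)=CC(=O)[C@H]1C(=O)NCC(C)C
F6 | step 7 | allylic alcohol from 12 (hydroxyl cis to the adjacent carboxamide, trans to the heptenyl group) | CCCCC/C=C/[C@H]1[C@H](C(=O)NCC(C)C)C(CCCCC)=C[C@H](O)[C@@H]1C(=O)NCC(C)C
F7 | step 7 | N-allyl-N-(2-nitrobenzenesulfonyl)hydrazine (nitrogen trans to the adjacent carboxamide) | CCCCC/C=C/[C@H]1[C@H](C(=O)NCC(C)C)C(CCCCC)=C[C@@H](N(N)S(=O)(=O)c2ccccc2[N+](=O)[O-])[C@@H]1C(=O)NCC(C)C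
F8 | step 3 | 2-(ethoxymethylidene)-N-(2-methylpropyl)-3-oxooctanamide | CCOC=C(C(=O)CCCCC)C(=O)NCC(C)C
F9 | step 3 | lithium bis[(E)-hept-1-enyl]cuprate | [Li+].CCCCC/C=C/[Cu-]/C=C/CCCCC
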